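The constant Monday's run offers you is a time constant per catalyst, the turnover time: the minutes one free catalyst takes to release one target. To read it, put everything on the substrate charge. Monday's load, catalyst charged as a fraction of substrate charged, is 7.75%, so a target fraction divided by the load counts turnovers.

| setting | Monday's | autumn | noon | midnight |
|---|---|---|---|---|
| substrate | 0.40 M | 0.40 M | 0.40 M | 0.40 M |
| free catalyst | 31 mM | 10 mM | 15 mM | 20 mM |
| remark | run made earlier |  |  |  |
| time |  | 40 min | 40 min | 40 min |

Monday's run (percent of the substrate charged)

| time / min | target / % |
|---|---|
| 2.00 | 1.2 |
| 5.00 | 2.2 |
| 10.0 | 5.0 |
| 15.0 | 7.5 |
| 20.0 | 8.2 |
| 30.0 | 10.4 |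

(each reading ± 0.5 percentage points)

* [target] at the end for autumn, noon, midnight, in this order
* the course of these numbers from the first flask to the last (falls all the way / hardly changes / falls, then rises / rises all the way / rises, then falls)

- "hardly changes" means that all values lie within two and a half points (for a concentration: within two and a half percent of the largest)
- no earlier run changes the charge of free catalyst; that part of a forecast is a guess

Now run Monday's flask slowly. Over the first 10.0 min target reaches 5.0%, so one turnover takes 15.5 min. In the middle window, up to 20.0 min, a turnover takes 24.2 min. In the last window, up to 30.0 min, it takes 35.2 min, which is longer than at the start. The readings show target and nothing else, so they do not say which step slows. What matters for the end of the run is that the clock lengthens, so you extend from the last window, not the first. That window is soft: its rise of 2.2 percentage points is the difference of two readings, each scattering by 0.5 points.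

The reading at 30.0 min counts 1.34 turnovers in Monday's flask. The remaining 10.0 min at the last turnover time add 0.284. That gives the turnover count at the asked time, target made per catalyst charged, of 1.63. The substrate charge is the same in every flask, but no run changes the catalyst, so carrying this count to other loads is a guess. Multiplying it by each load, you expect target fractions of 4.06% for autumn, 6.10% for noon and 8.13% for midnight, rising with the load.

The forecast gave 0.017 M, 0.025 M and 0.033 M, rises all the way, on the ground that “More catalyst should give more target”.

The flasks give 0.0179 M, 0.0265 M and 0.0349 M, rises all the way; as fractions of the substrate charge these are 4.46%, 6.61% and 8.71%.

    substrate + free catalyst ⇌ catalyst intermediate A (K = 1.30 /M, k = 0.200 /M/s)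
    catalyst intermediate A → catalyst intermediate B (k = 0.00480 /s)
    catalyst intermediate B → free catalyst + target (k = 0.0160 /s)
    2 substrate → self-condensation product (k = 0.00190 /M/s)

Counted per catalyst, the autumn flask makes 1.79 turnovers and the midnight flask 1.74, a little above your 1.63. Of the effects tried on the autumn flask, the largest single one holding this count down is the falling back of catalyst intermediate A to substrate and free catalyst . The simulated autumn run without that falling back reaches 0.0749 M, which is 7.49 turnovers.

The earlier runs and the new flask stem from a simulated flask for an exercise, noise included.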